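**Strategy.** The tetramer (units 1–4, top epicatechin to terminal epicatechin) is divided at C4(unit 2)–C8(unit 3) into two dimers. The plan rests on building ring C of unit 4 after the C4(unit 3)–C6(unit 4) bond exists. In unit 4, O1 on C8a of ring A lies para to C6, and C4 is a methylene. Heating the para-O 1-arylpropargyl ether of the benzylated unit 3–bromophloroglucinol adduct therefore forms C4–C4a by a [3,3] shift and O1–C2 by oxa-6π closure in one operation, giving a flav-3-ene that can only be 4→6 linked. The bromine on the second ortho carbon becomes the C8 cap for the later fragment union; C2 and C3 are set afterwards through the flavan-3-one.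

Key step: step 11

Assumption: (−)-epiafzelechin (23) is bought as the isolated natural product; the (R,R) catalyst in step 14 is chosen by treating C2 (oxygen- and aryl-bearing) as the large flank of the ketone, and a small test on 20 with both catalyst enantiomers would confirm the choice.

Remark: the two carbons ortho to the para oxygen of 9 are constitutionally equivalent, so the bromine is not what directs the sigmatropic shift; it is kept in 13 because it blocks C8 of unit 4 in step 20 and leaves in step 21.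

Step 1
Reactants: 1 (−)-epicatechin
Product: 2 5,7,3',4'-tetra-O-benzyl-(−)-epicatechin
Conditions: BnBr, K2CO3, DMF, 0 °C → rt
Reagents that add atoms: benzyl bromide, BrCc1ccccc1
Why: Williamson ether synthesis with a carbonate base alkylates only the four phenols, leaving the secondary 3-OH free and C2/C3 untouched.

Step 2
Reactants: 2 5,7,3',4'-tetra-O-benzyl-(−)-epicatechin
Product: 3 3,5,7,3',4'-penta-O-benzyl-(−)-epicatechin
Conditions: NaH, BnBr, nBu4NI (cat.), DMF, 0 °C → rt
Reagents that add atoms: benzyl bromide, BrCc1ccccc1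
Why: Williamson ether synthesis through the sodium alkoxide of the 3-OH; with every phenol capped, no quinone-methide ring opening can epimerise C2.

Step 3
Reactants: 3 3,5,7,3',4'-penta-O-benzyl-(−)-epicatechin
Product: 4 3,5,7,3',4'-penta-O-benzyl-4β-(2-ethoxyethoxy)epicatechin (C4 ether trans to the 3-OBn group)
Conditions: DDQ, 2-ethoxyethanol, CH2Cl2, rt
Reagents that add atoms: 2-ethoxyethanol, CCOCCO
Why: DDQ benzylic oxidation abstracts hydride from C4 to give a cation stabilised by O1 and the 5,7-oxygens, and the alcohol adds anti to the 3-OBn group, giving the 4β ether (a configuration that is lost again on later ionisation).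

Step 4
Reactants: 4 penta-O-benzyl-4β-(2-ethoxyethoxy)epicatechin; 5 phloroglucinol (5 equiv)
Product: 6 4β-(2,4,6-trihydroxyphenyl)-3,5,7,3',4'-penta-O-benzylepicatechin
Conditions: BF3·OEt2 (0.5 equiv), THF–CH2Cl2, −20 → 0 °C
Reagents that add atoms: none
Why: Friedel–Crafts alkylation: the Lewis acid ionises the C4 ether and the excess of the symmetric triphenol attacks through carbon anti to the cis 2-aryl and 3-OBn groups, which sets the 4β (3,4-trans) centre of unit 3 and outcompetes self-condensation.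

Step 5
Reactants: 6 4β-(2,4,6-trihydroxyphenyl)-penta-O-benzylepicatechin
Product: 7 4β-[2,6-dihydroxy-4-(triisopropylsilyloxy)phenyl]-penta-O-benzylepicatechin
Conditions: TIPSCl (1.05 equiv), imidazole, DMF, −20 → 0 °C
Reagents that add atoms: triisopropylsilyl chloride, CC(C)[Si](Cl)(C(C)C)C(C)C
Why: Silyl ether formation under steric control: the two hydroxyls ortho to the bulky flavan-4-yl group are shielded, so the hindered chlorosilane should react at the open para hydroxyl.

Step 6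
Reactants: 7 para-O-silyl diol
Product: 8 4β-[2,6-bis(benzyloxy)-4-(triisopropylsilyloxy)phenyl]-penta-O-benzylepicatechin
Conditions: BnBr, K2CO3, nBu4NI (cat.), acetone, 50 °C
Reagents that add atoms: benzyl bromide, BrCc1ccccc1
Why: Williamson ether synthesis of the two remaining phenols in a dry aprotic medium, in which the hindered aryl silyl ether is expected to survive.

Step 7
Reactants: 8 para-O-silyl dibenzyl ether
Product: 9 4β-[2,6-bis(benzyloxy)-4-hydroxyphenyl]-penta-O-benzylepicatechin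
Conditions: TBAF, AcOH, THF, 0 °C
Reagents that add atoms: none
Why: Fluoride-mediated desilylation, buffered with acetic acid, frees the single para phenol without touching benzyl ethers.

Step 8
Reactants: 9 para phenol
Product: 10 4β-[2,6-bis(benzyloxy)-3-bromo-4-hydroxyphenyl]-penta-O-benzylepicatechin
Conditions: NBS (1.0 equiv), CH2Cl2, −78 °C
Reagents that add atoms: N-bromosuccinimide, O=C1CCC(=O)N1Br
Why: Electrophilic aromatic bromination ortho to the free phenol (para position blocked, both ortho carbons equivalent); the phenol ring should react much faster than the all-ether ring A of unit 3, so one equivalent at low temperature should leave C8 of unit 3 free.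

Step 9
Reactants: 11 3,4-bis(benzyloxy)benzaldehyde
Product: 12 rac-1-[3,4-bis(benzyloxy)phenyl]prop-2-yn-1-ol
Conditions: HC≡CMgBr, THF, 0 °C; aq NH4Cl
Reagents that add atoms: ethynylmagnesium bromide, C#C[Mg]Br
Why: Grignard addition of the acetylide to the aldehyde; the racemic carbinol is acceptable because this centre is destroyed in step 11.

Step 10
Reactants: 10 bromophenol; 12 rac-1-[3,4-bis(benzyloxy)phenyl]prop-2-yn-1-ol
Product: 13 4β-{2,6-bis(benzyloxy)-3-bromo-4-[1-(3,4-bis(benzyloxy)phenyl)prop-2-yn-1-yloxy]phenyl}-penta-O-benzylepicatechin (both propargylic epimers)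
Conditions: PPh3, DIAD, toluene, 0 °C → rt
Reagents that add atoms: none
Why: Mitsunobu reaction: the acidic ortho-bromophenol is the only pronucleophile and the secondary propargylic alcohol the only alcohol present, so O-alkylation should give the aryl propargyl ether under neutral conditions.

Step 11
Reactants: 13 para-O-(1-arylpropargyl) ether
Product: 17 8-bromo-5,7,3',4'-tetra-O-benzylflav-3-ene of unit 4 carrying penta-O-benzylepicatechin-4β-yl (unit 3) at C6 (C2 epimer mixture), via allenyl cyclohexadienone 14 (not isolated), via ortho-allenylphenol 15 (not isolated), via ortho-quinone methide 16 (not isolated)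
Conditions: PhNEt2, 170 °C, argon, sealed tube
Reagents that add atoms: none
Why: Heating drives a propargyl Claisen rearrangement in which the O–C(propargylic) bond breaks and the alkyne terminus bonds to the unsubstituted ortho carbon (future C4a), giving dienone 14; enolisation to 15 and a 1,5-hydrogen shift from the phenol to the central allene carbon give the Z-configured ortho-quinone methide 16. Oxa-6π electrocyclisation of the O=C8a–C4a=C4–C3=C2 triene then re-forms O1–C2 and closes ring C as a six-membered 2H-pyran by a thermally allowed disrotatory closure. The closest known reaction type is the thermal conversion of aryl propargyl ethers into 2H-chromenes. No stereocentre needs control: C2 forms as both epimers and is corrected through ketone 20 in step 14, while C2–C4 of unit 3 are untouched. The only selectivity needed is regiochemical and lies in the substrate: the ether oxygen is para to the carbon bearing unit 3, so ring C can only be fused with unit 3 at C6, and a shift to the brominated ortho carbon gives a dienone that cannot enolise and should revert. The 1-aryl group weakens the breaking C–O bond, so the shift should run below the temperature needed for simple propargyl ethers, and the amine solvent suppresses acid-induced ionisation of this doubly activated ether.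

Step 12
Reactants: 17 flav-3-ene
Product: 19 2,3-trans-flavan-3-ol of unit 4 (both trans diastereomers) carrying unit 3 at C6, via C3 alkylborane 18 (not isolated)
Conditions: BH3·THF, THF, 0 °C → rt; then NaOH, H2O2, 0 °C
Reagents that add atoms: borane–tetrahydrofuran, B.C1CCOC1 (boron held only in 18); hydrogen peroxide, OO
Why: Hydroboration–oxidation: syn addition of H–B across C3=C4 anti to the 2-aryl group, with boron at C3 (remote from the electron-rich ring A), followed by oxidation with retention, should give the 2,3-trans 3-ol from each C2 epimer.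

Step 13
Reactants: 19 2,3-trans-flavan-3-ols
Product: 20 flavan-3-one of unit 4 (C2 epimer mixture) carrying unit 3 at C6
Conditions: Dess–Martin periodinane, NaHCO3, CH2Cl2, 0 °C → rt
Reagents that add atoms: none
Why: Dess–Martin oxidation converts both alcohols into one constitutional ketone under buffered, non-epimerising conditions for the rest of the molecule; the crude ketone is used at once.

Step 14
Reactants: 20 flavan-3-one
Product: 21 penta-O-benzylepicatechin-(4β→6)-8-bromo-5,7,3',4'-tetra-O-benzylepicatechin (unit 4: 2R,3R, free 3-OH)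
Conditions: RuCl(p-cymene)[(R,R)-TsDPEN] (cat.), HCO2H–Et3N (5:2), DMF, 40 °C
Reagents that add atoms: none
Why: Noyori-type asymmetric transfer hydrogenation with dynamic kinetic resolution: C2 (α to the ketone, benzylic and oxygen-bearing) epimerises through the enol under the amine, the chiral ruthenium hydride should reduce the 2R ketone faster, and hydride delivery anti to the 2-aryl group sets C3 as the 2,3-cis (2R,3R) alcohol.

Step 15
Reactants: 4 penta-O-benzyl-4β-(2-ethoxyethoxy)epicatechin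
Product: 22 8-bromo-3,5,7,3',4'-penta-O-benzyl-4β-(2-ethoxyethoxy)epicatechin
Conditions: NBS (1.05 equiv), CH2Cl2, −78 → 0 °C
Reagents that add atoms: N-bromosuccinimide, O=C1CCC(=O)N1Br
Why: Electrophilic aromatic bromination of ring A at C8, the more accessible of its two free positions (C6 lies between two benzyloxy groups), under neutral conditions that leave the C4 ether intact.

Step 16
Reactants: 23 (−)-epiafzelechin
Product: 24 5,7,4'-tri-O-benzyl-(−)-epiafzelechin
Conditions: BnBr, K2CO3, DMF, 0 °C → rt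
Reagents that add atoms: benzyl bromide, BrCc1ccccc1
Why: Williamson ether synthesis of the three phenols only, as in step 1.

Step 17
Reactants: 24 5,7,4'-tri-O-benzyl-(−)-epiafzelechin
Product: 25 8-bromo-5,7,4'-tri-O-benzyl-(−)-epiafzelechin
Conditions: NBS (1.0 equiv), CH2Cl2, −78 → 0 °C
Reagents that add atoms: N-bromosuccinimide, O=C1CCC(=O)N1Br
Why: Electrophilic aromatic bromination at C8, which leaves C6 as the only nucleophilic ring-A position of unit 2.

Step 18
Reactants: 22 8-bromo-penta-O-benzyl-4β-(2-ethoxyethoxy)epicatechin; 25 8-bromo-5,7,4'-tri-O-benzylepiafzelechin (2–3 equiv)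
Product: 26 8-bromo-penta-O-benzylepicatechin-(4β→6)-8-bromo-5,7,4'-tri-O-benzylepiafzelechin
Conditions: TMSOTf (cat.), CH2Cl2, −78 → −40 °C
Reagents that add atoms: none
Why: Lewis-acid Friedel–Crafts alkylation: the C4 cation of 22 cannot self-condense because its own C8 is brominated, 25 can react only at C6, and attack anti to the 3-OBn group sets the 4β centre of unit 1.

Step 19
Reactants: 26 unit 1–unit 2 dimer
Product: 27 dimer 26 carrying a 4β-(2-ethoxyethoxy) group at C4 of the epiafzelechin unit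
Conditions: DDQ, 2-ethoxyethanol, CH2Cl2, rt
Reagents that add atoms: 2-ethoxyethanol, CCOCCO
Why: DDQ benzylic oxidation at the only ring-C methylene (C4 of unit 2); the diarylmethine C4–H of unit 1 is shielded and cannot easily align with both rings, and the alcohol should add trans to the free 3-OH.

Step 20
Reactants: 27 C4-activated unit 1–unit 2 dimer; 21 unit 3–unit 4 dimer (1.5 equiv)
Product: 28 fully protected tetramer (17 benzyl ethers; bromine at C8 of units 1, 2 and 4; free 3-OH on units 2 and 4)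
Conditions: TMSOTf (cat.), CH2Cl2, −78 → −40 °C
Reagents that add atoms: none
Why: Lewis-acid Friedel–Crafts alkylation: C8 of unit 3 is the most nucleophilic position left (C8 of unit 4 is brominated, C6 of unit 3 is flanked by two benzyloxy groups), and attack anti to the 3-OH and 2-aryl of unit 2 sets its 4β centre.

Step 21
Reactants: 28 protected tetramer
Product: 29 epicatechin-(4β→6)-epiafzelechin-(4β→8)-epicatechin-(4β→6)-epicatechin (CNP0103636.1)
Conditions: H2 (1 atm), Pd(OH)2/C, Et3N (3.3 equiv), THF–MeOH–H2O, rt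
Reagents that add atoms: none
Why: Catalytic hydrogenolysis should cleave all seventeen benzyl ethers and the three aryl C–Br bonds under near-neutral conditions that leave the interflavan bonds and all eleven stereocentres alone.

**Compound list**

1 | (−)-epicatechin, (2R,3R) | O[C@@H]1Cc2c(O)cc(O)cc2O[C@@H]1c1ccc(O)c(O)c1 | starting material
2 | 5,7,3',4'-tetra-O-benzyl-(−)-epicatechin | O[C@@H]1Cc2c(OCc3ccccc3)cc(OCc3ccccc3)cc2O[C@@H]1c1ccc(OCc2ccccc2)c(OCc2ccccc2)c1 | intermediate
3 | 3,5,7,3',4'-penta-O-benzyl-(−)-epicatechin | C(O[C@@H]1Cc2c(OCc3ccccc3)cc(OCc3ccccc3)cc2O[C@@H]1c1ccc(OCc2ccccc2)c(OCc2ccccc2)c1)c1ccccc1 | intermediate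
4 | penta-O-benzyl-4β-(2-ethoxyethoxy)epicatechin (3,4-trans) | CCOCCO[C@H]1c2c(OCc3ccccc3)cc(OCc3ccccc3)cc2O[C@H](c2ccc(OCc3ccccc3)c(OCc3ccccc3)c2)[C@@H]1OCc1ccccc1 | intermediate
5 | phloroglucinol | Oc1cc(O)cc(O)c1 | starting material
6 | 4β-(2,4,6-trihydroxyphenyl)-penta-O-benzylepicatechin | Oc1cc(O)c([C@H]2c3c(OCc4ccccc4)cc(OCc4ccccc4)cc3O[C@H](c3ccc(OCc4ccccc4)c(OCc4ccccc4)c3)[C@@H]2OCc2ccccc2)c(O)c1 | intermediate
7 | 4β-[2,6-dihydroxy-4-(triisopropylsilyloxy)phenyl]-penta-O-benzylepicatechin | CC(C)[Si](C(C)C)(C(C)C)Oc1cc(O)c([C@H]2c3c(OCc4ccccc4)cc(OCc4ccccc4)cc3O[C@H](c3ccc(OCc4ccccc4)c(OCc4ccccc4)c3)[C@@H]2OCc2ccccc2)c(O)c1 | intermediate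
8 | 4β-[2,6-bis(benzyloxy)-4-(triisopropylsilyloxy)phenyl]-penta-O-benzylepicatechin | CC(C)[Si](C(C)C)(C(C)C)Oc1cc(OCc2ccccc2)c([C@H]2c3c(OCc4ccccc4)cc(OCc4ccccc4)cc3O[C@H](c3ccc(OCc4ccccc4)c(OCc4ccccc4)c3)[C@@H]2OCc2ccccc2)c(OCc2ccccc2)c1 | intermediate
9 | 4β-[2,6-bis(benzyloxy)-4-hydroxyphenyl]-penta-O-benzylepicatechin | Oc1cc(OCc2ccccc2)c([C@H]2c3c(OCc4ccccc4)cc(OCc4ccccc4)cc3O[C@H](c3ccc(OCc4ccccc4)c(OCc4ccccc4)c3)[C@@H]2OCc2ccccc2)c(OCc2ccccc2)c1 | intermediate
10 | 4β-[2,6-bis(benzyloxy)-3-bromo-4-hydroxyphenyl]-penta-O-benzylepicatechin | Oc1c(Br)c(OCc2ccccc2)c([C@H]2c3c(OCc4ccccc4)cc(OCc4ccccc4)cc3O[C@H](c3ccc(OCc4ccccc4)c(OCc4ccccc4)c3)[C@@H]2OCc2ccccc2)c(OCc2ccccc2)c1 | intermediate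
11 | 3,4-bis(benzyloxy)benzaldehyde | O=Cc1ccc(OCc2ccccc2)c(OCc2ccccc2)c1 | starting material
12 | rac-1-[3,4-bis(benzyloxy)phenyl]prop-2-yn-1-ol | C#CC(O)c1ccc(OCc2ccccc2)c(OCc2ccccc2)c1 | intermediate
13 | para-O-[1-(3,4-bis(benzyloxy)phenyl)prop-2-yn-1-yl] ether of 10 (both propargylic epimers) | C#CC(Oc1c(Br)c(OCc2ccccc2)c([C@H]2c3c(OCc4ccccc4)cc(OCc4ccccc4)cc3O[C@H](c3ccc(OCc4ccccc4)c(OCc4ccccc4)c3)[C@@H]2OCc2ccccc2)c(OCc2ccccc2)c1)c1ccc(OCc2ccccc2)c(OCc2ccccc2)c1 | intermediate
14 | 6-(3-arylallenyl)cyclohexa-2,4-dienone from the [3,3] shift (new sp3 carbon and allene axis uncontrolled) | O=C1C(Br)=C(OCc2ccccc2)C([C@H]2c3c(OCc4ccccc4)cc(OCc4ccccc4)cc3O[C@H](c3ccc(OCc4ccccc4)c(OCc4ccccc4)c3)[C@@H]2OCc2ccccc2)=C(OCc2ccccc2)C1C=C=Cc1ccc(OCc2ccccc2)c(OCc2ccccc2)c1 | intermediate (not isolated)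
15 | ortho-(3-arylallenyl)phenol | Oc1c(Br)c(OCc2ccccc2)c([C@H]2c3c(OCc4ccccc4)cc(OCc4ccccc4)cc3O[C@H](c3ccc(OCc4ccccc4)c(OCc4ccccc4)c3)[C@@H]2OCc2ccccc2)c(OCc2ccccc2)c1C=C=Cc1ccc(OCc2ccccc2)c(OCc2ccccc2)c1 | intermediate (not isolated)
16 | ortho-quinone methide with a Z-styryl terminus | O=C1C(Br)=C(OCc2ccccc2)C([C@H]2c3c(OCc4ccccc4)cc(OCc4ccccc4)cc3O[C@H](c3ccc(OCc4ccccc4)c(OCc4ccccc4)c3)[C@@H]2OCc2ccccc2)=C(OCc2ccccc2)C1=C/C=C\c1ccc(OCc2ccccc2)c(OCc2ccccc2)c1 | intermediate (not isolated)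
17 | 8-bromo-5,7,3',4'-tetra-O-benzylflav-3-ene of unit 4 with unit 3 at C6 (C2 epimers) | C1=CC(c2ccc(OCc3ccccc3)c(OCc3ccccc3)c2)Oc2c(Br)c(OCc3ccccc3)c([C@H]3c4c(OCc5ccccc5)cc(OCc5ccccc5)cc4O[C@H](c4ccc(OCc5ccccc5)c(OCc5ccccc5)c4)[C@@H]3OCc3ccccc3)c(OCc3ccccc3)c12 | intermediate
18 | flavan-3-ylborane of unit 4, boron trans to the 2-aryl group (both trans diastereomers; unit 4 centres left open) | BC1Cc2c(OCc3ccccc3)c([C@H]3c4c(OCc5ccccc5)cc(OCc5ccccc5)cc4O[C@H](c4ccc(OCc5ccccc5)c(OCc5ccccc5)c4)[C@@H]3OCc3ccccc3)c(OCc3ccccc3)c(Br)c2OC1c1ccc(OCc2ccccc2)c(OCc2ccccc2)c1 | intermediate (not isolated)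
19 | 2,3-trans-flavan-3-ol of unit 4 with unit 3 at C6 (both trans diastereomers; unit 4 centres left open) | OC1Cc2c(OCc3ccccc3)c([C@H]3c4c(OCc5ccccc5)cc(OCc5ccccc5)cc4O[C@H](c4ccc(OCc5ccccc5)c(OCc5ccccc5)c4)[C@@H]3OCc3ccccc3)c(OCc3ccccc3)c(Br)c2OC1c1ccc(OCc2ccccc2)c(OCc2ccccc2)c1 | intermediate
20 | flavan-3-one of unit 4 with unit 3 at C6 (C2 epimers) | O=C1Cc2c(OCc3ccccc3)c([C@H]3c4c(OCc5ccccc5)cc(OCc5ccccc5)cc4O[C@H](c4ccc(OCc5ccccc5)c(OCc5ccccc5)c4)[C@@H]3OCc3ccccc3)c(OCc3ccccc3)c(Br)c2OC1c1ccc(OCc2ccccc2)c(OCc2ccccc2)c1 | intermediate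
21 | penta-O-benzylepicatechin-(4β→6)-8-bromo-5,7,3',4'-tetra-O-benzylepicatechin | c1c(OCc3ccccc3)cc(OCc3ccccc3)c2c1O[C@H](c1ccc(OCc3ccccc3)c(OCc3ccccc3)c1)[C@H](OCc1ccccc1)[C@H]2c1c(OCc3ccccc3)c(Br)c2c(c1OCc3ccccc3)C[C@@H](O)[C@@H](c1ccc(OCc3ccccc3)c(OCc3ccccc3)c1)O2 | intermediate
22 | 8-bromo-penta-O-benzyl-4β-(2-ethoxyethoxy)epicatechin | CCOCCO[C@H]1c2c(OCc3ccccc3)cc(OCc3ccccc3)c(Br)c2O[C@H](c2ccc(OCc3ccccc3)c(OCc3ccccc3)c2)[C@@H]1OCc1ccccc1 | intermediate
23 | (−)-epiafzelechin, (2R,3R) | O[C@@H]1Cc2c(O)cc(O)cc2O[C@@H]1c1ccc(O)cc1 | starting material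
24 | 5,7,4'-tri-O-benzyl-(−)-epiafzelechin | O[C@@H]1Cc2c(OCc3ccccc3)cc(OCc3ccccc3)cc2O[C@@H]1c1ccc(OCc2ccccc2)cc1 | intermediate
25 | 8-bromo-5,7,4'-tri-O-benzyl-(−)-epiafzelechin | O[C@@H]1Cc2c(OCc3ccccc3)cc(OCc3ccccc3)c(Br)c2O[C@@H]1c1ccc(OCc2ccccc2)cc1 | intermediate
26 | 8-bromo-penta-O-benzylepicatechin-(4β→6)-8-bromo-5,7,4'-tri-O-benzylepiafzelechin | O(Cc1ccccc1)c1ccc([C@H]2Oc3c(Br)c(OCc4ccccc4)c([C@H]4c5c(OCc6ccccc6)cc(OCc6ccccc6)c(Br)c5O[C@H](c5ccc(OCc6ccccc6)c(OCc6ccccc6)c5)[C@@H]4OCc4ccccc4)c(OCc4ccccc4)c3C[C@H]2O)cc1 | intermediate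
27 | dimer 26 with 4β-(2-ethoxyethoxy) at C4 of the epiafzelechin unit | O(Cc1ccccc1)c1ccc([C@H]2Oc3c(Br)c(OCc4ccccc4)c([C@H]4c5c(OCc6ccccc6)cc(OCc6ccccc6)c(Br)c5O[C@H](c5ccc(OCc6ccccc6)c(OCc6ccccc6)c5)[C@@H]4OCc4ccccc4)c(OCc4ccccc4)c3[C@H](OCCOCC)[C@H]2O)cc1 | intermediate
28 | protected tetramer (17 benzyl ethers, three C8 bromines, free 3-OH on units 2 and 4) | O(Cc1ccccc1)c1ccc([C@H]2Oc3c(Br)c(OCc4ccccc4)c([C@H]4c5c(OCc6ccccc6)cc(OCc6ccccc6)c(Br)c5O[C@H](c5ccc(OCc6ccccc6)c(OCc6ccccc6)c5)[C@@H]4OCc4ccccc4)c(OCc4ccccc4)c3[C@H](c7c(OCc9ccccc9)cc(OCc9ccccc9)c8c7O[C@H](c7ccc(OCc9ccccc9)c(OCc9ccccc9)c7)[C@H](OCc7ccccc7)[C@H]8c7c(OCc9ccccc9)c(Br)c8c(c7OCc9ccccc9)C[C@@H](O)[C@@H](c7ccc(OCc9ccccc9)c(OCc9ccccc9)c7)O8)[C@H]2O)cc1 | intermediate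
29 | epicatechin-(4β→6)-epiafzelechin-(4β→8)-epicatechin-(4β→6)-epicatechin (CNP0103636.1) | Oc1ccc([C@H]2Oc3cc(O)c([C@H]4c5c(O)cc(O)cc5O[C@H](c5ccc(O)c(O)c5)[C@@H]4O)c(O)c3[C@H](c3c(O)cc(O)c4c3O[C@H](c3ccc(O)c(O)c3)[C@H](O)[C@H]4c3c(O)cc4c(c3O)C[C@@H](O)[C@@H](c3ccc(O)c(O)c3)O4)[C@H]2O)cc1 | target

**Totals**

Total step count: 21. Longest linear sequence: 15 steps (steps 1–8, 10–14, 20, 21).

**Steps most likely to fail**

1. Step 11. Heterolysis of the doubly activated propargylic C–O bond, or diversion of the allenyl intermediates, may outrun the sigmatropic pathway at the temperature required. Fallback (builds the same ring from an enal instead of an alkyne): setting out from phenol 10, aldehyde 11 would be homologated by Wittig reaction with Ph3P=CHCHO to (E)-3-[3,4-bis(benzyloxy)phenyl]prop-2-enal F1. Heating 10, F1 and PhB(OH)2 with catalytic propionic acid in toluene with water removal should alkylate the free carbon ortho to the phenol and give the 2-phenyl-4H-1,3,2-benzodioxaborinine F2. On continued heating F2 should fragment to an ortho-quinone methide, whose oxa-6π closure rejoins the route at flavene 17.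

2. Step 14. Catalyst control may be mismatched with the chiral unit 3, or C2 epimerisation may be slower than reduction, so that facial and epimer selectivity are poor. Fallback (substrate control plus recycling): setting out from ketone 20, LiBH(s-Bu)3 in THF at −78 °C should add hydride anti to the 2-aryl group of each C2 epimer, giving only 2,3-cis alcohols, namely 21 and its unit 4 (2S,3S) diastereomer F3. These are diastereomers and would be separated by chromatography; F3 would be returned to 20 by Dess–Martin oxidation, re-equilibrated at C2 with DBU and reduced again, so the route is rejoined at 21.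

3. Step 19. Hydride abstraction may lose site selectivity (the diarylmethine C4–H of unit 1 or benzyl ether methylenes competing with the hindered C4 methylene of unit 2), or over-oxidation may occur. Fallback (leaving group installed before dimerisation, orthogonal activation): setting out from 25, DDQ and 2-ethoxyethanol should give monomeric 8-bromo-5,7,4'-tri-O-benzyl-4β-(2-ethoxyethoxy)epiafzelechin F4. BF3·OEt2 and 2,6-dimethylbenzenethiol would exchange the ether for sulfur, giving 8-bromo-5,7,4'-tri-O-benzyl-4β-[(2,6-dimethylphenyl)sulfanyl]epiafzelechin F5, which is inert to hard Lewis acids. F5 would be coupled through C6 with 22 under BF3·OEt2 at −78 °C to give the dimeric thioether F6. Activation of F6 with N-iodosuccinimide in the presence of 21 should then join the route at 28.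

**Further compounds**

F1 | step 11 | (E)-3-[3,4-bis(benzyloxy)phenyl]prop-2-enal | O=C/C=C/c1ccc(OCc2ccccc2)c(OCc2ccccc2)c1
F2 | step 11 | 2-phenyl-4-[(E)-2-(3,4-bis(benzyloxy)phenyl)ethenyl]-4H-1,3,2-benzodioxaborinine formed from 10 and F1 (C4 of the boron ring uncontrolled) | c1ccccc1B1OC(/C=C/c2ccc(OCc3ccccc3)c(OCc3ccccc3)c2)c2c(OCc3ccccc3)c([C@H]3c4c(OCc5ccccc5)cc(OCc5ccccc5)cc4O[C@H](c4ccc(OCc5ccccc5)c(OCc5ccccc5)c4)[C@@H]3OCc3ccccc3)c(OCc3ccccc3)c(Br)c2O1
F3 | step 14 | diastereomer of 21 with (2S,3S) configuration in unit 4 | c1c(OCc3ccccc3)cc(OCc3ccccc3)c2c1O[C@H](c1ccc(OCc3ccccc3)c(OCc3ccccc3)c1)[C@H](OCc1ccccc1)[C@H]2c1c(OCc3ccccc3)c(Br)c2c(c1OCc3ccccc3)C[C@H](O)[C@H](c1ccc(OCc3ccccc3)c(OCc3ccccc3)c1)O2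
F4 | step 19 | 8-bromo-5,7,4'-tri-O-benzyl-4β-(2-ethoxyethoxy)epiafzelechin | CCOCCO[C@H]1c2c(OCc3ccccc3)cc(OCc3ccccc3)c(Br)c2O[C@H](c2ccc(OCc3ccccc3)cc2)[C@@H]1O
F5 | step 19 | 8-bromo-5,7,4'-tri-O-benzyl-4β-[(2,6-dimethylphenyl)sulfanyl]epiafzelechin | Cc1cccc(C)c1S[C@H]1c2c(OCc3ccccc3)cc(OCc3ccccc3)c(Br)c2O[C@H](c2ccc(OCc3ccccc3)cc2)[C@@H]1O
F6 | step 19 | dimer 26 carrying a 4β-[(2,6-dimethylphenyl)sulfanyl] group at C4 of the epiafzelechin unit | O(Cc1ccccc1)c1ccc([C@H]2Oc3c(Br)c(OCc4ccccc4)c([C@H]4c5c(OCc6ccccc6)cc(OCc6ccccc6)c(Br)c5O[C@H](c5ccc(OCc6ccccc6)c(OCc6ccccc6)c5)[C@@H]4OCc4ccccc4)c(OCc4ccccc4)c3[C@H](Sc3c(C)cccc3C)[C@H]2O)cc1
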